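**Strategy**

The plan reads the dihydrofuran ring (O1–C2–C3–C3a–C7a) as a 3-formyl oxolane: the quaternary C3a carries C4, and O1 joins the aryl carbinol C2 to C7a. A Prins cyclisation–pinacol rearrangement of an aryl acetal of a (Z)-alkenyl 1,2-diol therefore makes C2–C3 and C3a–C7a in one operation and sets C2, C3 and C3a from one carbinol centre (C7a, taken from (R)-butane-1,2,4-triol), which the last step erases. The precursor is a 2-aryl-1,3-dioxane bearing the allylic alcohol. The carbocycle (C3a, C4–C7, C7a) is closed afterwards by an intramolecular Horner–Wadsworth–Emmons reaction and dehydrogenated.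

Key step: step 6

Remark: atom labels follow the benzofuran numbering of the target (O1, C2, C3, C3a, C4–C7, C7a) in all intermediates. The cationic intermediates 10 and 11 are drawn as free alcohols, with the tin Lewis acid left out.

**Route**

Step 1
Reactants: 1 acetaldehyde
Product: 2 1,1-dibromoprop-1-ene
Conditions: CBr4, PPh3, CH2Cl2, 0 °C
Reagents that add atoms: carbon tetrabromide, BrC(Br)(Br)Br
Why: Ramirez dibromo-olefination of an aliphatic aldehyde with the ylide formed from CBr4 and PPh3 is general and creates no stereocentre.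

Step 2
Reactants: 2 1,1-dibromoprop-1-ene
Product: 3 (4Z)-4-bromohexa-1,4-diene
Conditions: allyltributylstannane, Pd2(dba)3 (2.5 mol %), P(2-furyl)3 (15 mol %), toluene, 80 °C
Reagents that add atoms: allyltributylstannane, C=CC[Sn](CCCC)(CCCC)CCCC
Why: In this Stille coupling zerovalent palladium should insert into the less hindered C–Br bond trans to the methyl group of the 1,1-dibromoalkene, so the allyl group enters trans to methyl and the remaining bromine stays cis to it, which fixes the (Z)-bromoalkene.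

Step 3
Reactants: 4 (2R)-butane-1,2,4-triol; 5 3,4,5-trimethoxybenzaldehyde
Product: 6 [(2R,4R)-2-(3,4,5-trimethoxyphenyl)-1,3-dioxan-4-yl]methanol
Conditions: camphorsulfonic acid (5 mol %), toluene, reflux, Dean–Stark trap
Reagents that add atoms: none
Why: Thermodynamic acetalisation of a 1,2,4-triol with an aryl aldehyde should favour the six-membered 1,3-dioxane with both substituents equatorial (cis-2,4), which sets the acetal centre relative to the existing carbinol centre and leaves the primary hydroxyl free.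

Step 4
Reactants: 6 [(2R,4R)-2-(3,4,5-trimethoxyphenyl)-1,3-dioxan-4-yl]methanol
Product: 7 (2R,4R)-2-(3,4,5-trimethoxyphenyl)-1,3-dioxane-4-carbaldehyde
Conditions: (COCl)2, DMSO, CH2Cl2, −78 °C; then Et3N, −78 → 0 °C
Reagents that add atoms: none
Why: Swern oxidation converts the primary alcohol into the aldehyde under non-acidic conditions that should leave the acetal and the α-alkoxy stereocentre untouched.

Step 5
Reactants: 3 (4Z)-4-bromohexa-1,4-diene; 7 (2R,4R)-2-(3,4,5-trimethoxyphenyl)-1,3-dioxane-4-carbaldehyde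
Product: 9 (1S,2Z)-2-(prop-2-en-1-yl)-1-[(2R,4R)-2-(3,4,5-trimethoxyphenyl)-1,3-dioxan-4-yl]but-2-en-1-ol, via (4E)-hexa-1,4-dien-4-yllithium 8 (not isolated)
Conditions: 3, t-BuLi (2 equiv), Et2O, −78 °C; then 7, −78 °C; aq NH4Cl
Reagents that add atoms: none
Why: Bromine–lithium exchange proceeds with retention of alkene geometry, and non-chelated Felkin–Anh 1,2-addition to the α-alkoxy aldehyde should give mainly the anti (1S) carbinol, the minor 1R epimer being removed by chromatography.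

Step 6
Reactants: 9 (1S,2Z)-2-(prop-2-en-1-yl)-1-[(2R,4R)-2-(3,4,5-trimethoxyphenyl)-1,3-dioxan-4-yl]but-2-en-1-ol
Product: 13 (2R,3S,3aR,7aR)-3-methyl-3a-(prop-2-en-1-yl)-2-(3,4,5-trimethoxyphenyl)hexahydro-4H-furo[3,2-c]pyran-4-ol, via oxocarbenium ion 10 (not isolated), via oxanyl cation 11 (not isolated), via hydroxy aldehyde 12 (not isolated)
Conditions: SnCl4 (2 equiv), CH2Cl2, −78 → −20 °C; aq NaHCO3
Reagents that add atoms: none
Why: SnCl4 opens the aryl acetal at its less hindered primary C–O bond to give the (E)-oxocarbenium ion 10 on the C7a oxygen, C3 of the (Z)-trisubstituted alkene attacks it in a Prins cyclisation (new C2–C3 bond) to give the tertiary oxanyl cation 11, and a pinacol 1,2-shift of C7a from the carbinol carbon to C3a (new C3a–C7a bond) contracts the oxane to the oxolane and turns the carbinol into aldehyde 12, which the freed hydroxyethyl arm traps as lactol 13 (a 2-oxonia-Cope/aldol pathway would give the same two bonds). The closest known reaction type is the Prins cyclisation–pinacol rearrangement of allylic diol acetals to 3-acyl tetrahydrofurans. The transient oxane closes by 6-endo-trig attack on the oxocarbenium ion, the oxolane by ring contraction through the suprafacial 1,2-shift, and the lactol by 6-exo-trig addition of the hydroxyl to the aldehyde. Stereocontrol comes from a chair transition state with the C7a side chain, the aryl group and the carbinol hydroxyl equatorial: the aryl group at C2 ends cis to the C7a side chain, the (Z)-alkene geometry forces the C3 methyl axial and hence cis to the aryl group, and C7a adds to the face of C3a on which it already sits, so the formyl group ends cis to methyl, aryl and side chain and the allyl group trans. The step needs the trisubstituted alkene to react instead of the terminal allyl alkene and the productive acetal opening to win; the allyl alkene could only close a seven- or eight-membered ring, and the oxocarbenium ion on the primary oxygen has no six-membered cyclisation path and should revert.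

Step 7
Reactants: 13 (2R,3S,3aR,7aR)-3-methyl-3a-(prop-2-en-1-yl)-2-(3,4,5-trimethoxyphenyl)hexahydro-4H-furo[3,2-c]pyran-4-ol
Product: 14 [(2R,3S,4S,5R)-2-(2-hydroxyethyl)-4-methyl-3-(prop-2-en-1-yl)-5-(3,4,5-trimethoxyphenyl)oxolan-3-yl]methanol
Conditions: NaBH4, MeOH, 0 °C
Reagents that add atoms: none
Why: Borohydride reduces the lactol through its open hydroxy-aldehyde tautomer to the 1,5-diol without touching any stereocentre.

Step 8
Reactants: 14 [(2R,3S,4S,5R)-2-(2-hydroxyethyl)-4-methyl-3-(prop-2-en-1-yl)-5-(3,4,5-trimethoxyphenyl)oxolan-3-yl]methanol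
Product: 16 (2R,3S,3aS,7aR)-3-methyl-3a-(prop-2-en-1-yl)-2-(3,4,5-trimethoxyphenyl)hexahydro-4H-furo[3,2-c]pyran-6-one, via lactol 15 (not isolated)
Conditions: TEMPO (10 mol %), PhI(OAc)2 (2.5 equiv), CH2Cl2, rt
Reagents that add atoms: none
Why: In this oxoammonium-mediated oxidative lactonisation the unhindered primary alcohol of the hydroxyethyl arm should be oxidised much faster than the neopentyl CH2OH on the quaternary carbon, the aldehyde is trapped as the δ-lactol and this is oxidised on to the lactone with the carbonyl at C6.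

Step 9
Reactants: 16 (2R,3S,3aS,7aR)-3-methyl-3a-(prop-2-en-1-yl)-2-(3,4,5-trimethoxyphenyl)hexahydro-4H-furo[3,2-c]pyran-6-one
Product: 17 diethyl {(1RS)-3-[(2R,3S,4S,5R)-3-(hydroxymethyl)-4-methyl-3-(prop-2-en-1-yl)-5-(3,4,5-trimethoxyphenyl)oxolan-2-yl]-1-methoxy-2-oxopropyl}phosphonate
Conditions: (EtO)2P(O)CH2OMe (2.5 equiv), LiN(iPr)2 (2.5 equiv), THF, −78 °C; then 16; aq NH4Cl
Reagents that add atoms: diethyl (methoxymethyl)phosphonate, CCOP(=O)(COC)OCC
Why: Claisen-type acylation of the lithiated phosphonate by the lactone opens the ring to the β-ketophosphonate, the excess anion deprotonating the product so that it is not attacked twice, and the new C5 centre (a mixture) is destroyed in the next step.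

Step 10
Reactants: 17 diethyl {(1RS)-3-[(2R,3S,4S,5R)-3-(hydroxymethyl)-4-methyl-3-(prop-2-en-1-yl)-5-(3,4,5-trimethoxyphenyl)oxolan-2-yl]-1-methoxy-2-oxopropyl}phosphonate
Product: 19 (2R,3S,3aS,7aR)-5-methoxy-3-methyl-3a-(prop-2-en-1-yl)-2-(3,4,5-trimethoxyphenyl)-3,3a,7,7a-tetrahydro-1-benzofuran-6(2H)-one, via keto aldehyde 18 (not isolated)
Conditions: n-Pr4N[RuO4] (5 mol %), N-methylmorpholine N-oxide, 4 Å MS, CH2Cl2, rt; then LiCl, iPr2NEt, MeCN, rt
Reagents that add atoms: none
Why: Ley–Griffith oxidation of the neopentyl alcohol gives the non-enolisable aldehyde, and an intramolecular Horner–Wadsworth–Emmons reaction under mild lithium chloride–amine conditions should close the six-membered carbocycle at C4=C5 to the α-methoxy enone without epimerising or eliminating the β-alkoxy ketone.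

Step 11
Reactants: 19 (2R,3S,3aS,7aR)-5-methoxy-3-methyl-3a-(prop-2-en-1-yl)-2-(3,4,5-trimethoxyphenyl)-3,3a,7,7a-tetrahydro-1-benzofuran-6(2H)-one
Product: 21 (2R,3S,3aS)-5-methoxy-3-methyl-3a-(prop-2-en-1-yl)-2-(3,4,5-trimethoxyphenyl)-3,3a-dihydro-1-benzofuran-6(2H)-one, via lithium dienolate 20 (not isolated)
Conditions: LiN(iPr)2, THF, −78 °C; then PhS(Cl)=NtBu, −78 °C
Reagents that add atoms: none
Why: In this Mukaiyama dehydrogenation C7 is the only enolisable position, the cross-conjugated lithium enolate is sulfenylated at C7 by N-tert-butylbenzenesulfinimidoyl chloride and syn-elimination of the sulfenamide across C7–C7a at low temperature should give the cross-conjugated dienone, which removes the auxiliary C7a stereocentre.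

**Compound list**

1 | acetaldehyde | CC=O | starting material
2 | 1,1-dibromoprop-1-ene | CC=C(Br)Br | intermediate
3 | (4Z)-4-bromohexa-1,4-diene (bromine cis to the methyl group) | C=CC/C(Br)=C/C | intermediate
4 | (2R)-butane-1,2,4-triol | OC[C@H](O)CCO | starting material
5 | 3,4,5-trimethoxybenzaldehyde | COc1cc(C=O)cc(OC)c1OC | starting material
6 | [(2R,4R)-2-(3,4,5-trimethoxyphenyl)-1,3-dioxan-4-yl]methanol (cis-2,4) | OC[C@H]1CCO[C@@H](c2cc(OC)c(OC)c(OC)c2)O1 | intermediate
7 | (2R,4R)-2-(3,4,5-trimethoxyphenyl)-1,3-dioxane-4-carbaldehyde | O=C[C@H]1CCO[C@@H](c2cc(OC)c(OC)c(OC)c2)O1 | intermediate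
8 | (4E)-hexa-1,4-dien-4-yllithium (lithium cis to the methyl group) | C=CC/C([Li])=C/C | intermediate (not isolated)
9 | (1S,2Z)-2-(prop-2-en-1-yl)-1-[(2R,4R)-2-(3,4,5-trimethoxyphenyl)-1,3-dioxan-4-yl]but-2-en-1-ol | C=CC/C(=C/C)[C@H](O)[C@H]1CCO[C@@H](c2cc(OC)c(OC)c(OC)c2)O1 | intermediate
10 | (E)-oxocarbenium ion formed from 3,4,5-trimethoxybenzaldehyde and the C3 oxygen of (3R,4S,5Z)-5-(prop-2-en-1-yl)hept-5-ene-1,3,4-triol | C=CC/C(=C/C)[C@H](O)[C@@H](CCO)/[O+]=C/c1cc(OC)c(OC)c(OC)c1 | intermediate (not isolated)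
11 | 5-hydroxy-6-(2-hydroxyethyl)-3-methyl-4-(prop-2-en-1-yl)-2-(3,4,5-trimethoxyphenyl)oxan-4-ylium (aryl, hydroxyethyl and hydroxyl equatorial, methyl axial) | C=CC[C+]1[C@H](C)[C@H](c2cc(OC)c(OC)c(OC)c2)O[C@H](CCO)[C@H]1O | intermediate (not isolated)
12 | (2R,3R,4S,5R)-2-(2-hydroxyethyl)-4-methyl-3-(prop-2-en-1-yl)-5-(3,4,5-trimethoxyphenyl)oxolane-3-carbaldehyde | C=CC[C@]1(C=O)[C@@H](CCO)O[C@@H](c2cc(OC)c(OC)c(OC)c2)[C@H]1C | intermediate (not isolated)
13 | (2R,3S,3aR,7aR)-3-methyl-3a-(prop-2-en-1-yl)-2-(3,4,5-trimethoxyphenyl)hexahydro-4H-furo[3,2-c]pyran-4-ol (lactol, both anomers) | C=CC[C@]12C(O)OCC[C@H]1O[C@@H](c1cc(OC)c(OC)c(OC)c1)[C@H]2C | intermediate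
14 | [(2R,3S,4S,5R)-2-(2-hydroxyethyl)-4-methyl-3-(prop-2-en-1-yl)-5-(3,4,5-trimethoxyphenyl)oxolan-3-yl]methanol | C=CC[C@]1(CO)[C@@H](CCO)O[C@@H](c2cc(OC)c(OC)c(OC)c2)[C@H]1C | intermediate
15 | (2R,3S,3aS,7aR)-3-methyl-3a-(prop-2-en-1-yl)-2-(3,4,5-trimethoxyphenyl)hexahydro-4H-furo[3,2-c]pyran-6-ol (lactol, both anomers) | C=CC[C@]12COC(O)C[C@H]1O[C@@H](c1cc(OC)c(OC)c(OC)c1)[C@H]2C | intermediate (not isolated)
16 | (2R,3S,3aS,7aR)-3-methyl-3a-(prop-2-en-1-yl)-2-(3,4,5-trimethoxyphenyl)hexahydro-4H-furo[3,2-c]pyran-6-one (δ-lactone, carbonyl at C6) | C=CC[C@]12COC(=O)C[C@H]1O[C@@H](c1cc(OC)c(OC)c(OC)c1)[C@H]2C | intermediate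
17 | diethyl {(1RS)-3-[(2R,3S,4S,5R)-3-(hydroxymethyl)-4-methyl-3-(prop-2-en-1-yl)-5-(3,4,5-trimethoxyphenyl)oxolan-2-yl]-1-methoxy-2-oxopropyl}phosphonate | C=CC[C@]1(CO)[C@@H](CC(=O)C(OC)P(=O)(OCC)OCC)O[C@@H](c2cc(OC)c(OC)c(OC)c2)[C@H]1C | intermediate
18 | diethyl {(1RS)-3-[(2R,3R,4S,5R)-3-formyl-4-methyl-3-(prop-2-en-1-yl)-5-(3,4,5-trimethoxyphenyl)oxolan-2-yl]-1-methoxy-2-oxopropyl}phosphonate | C=CC[C@]1(C=O)[C@@H](CC(=O)C(OC)P(=O)(OCC)OCC)O[C@@H](c2cc(OC)c(OC)c(OC)c2)[C@H]1C | intermediate (not isolated)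
19 | (2R,3S,3aS,7aR)-5-methoxy-3-methyl-3a-(prop-2-en-1-yl)-2-(3,4,5-trimethoxyphenyl)-3,3a,7,7a-tetrahydro-1-benzofuran-6(2H)-one | C=CC[C@]12C=C(OC)C(=O)C[C@H]1O[C@@H](c1cc(OC)c(OC)c(OC)c1)[C@H]2C | intermediate
20 | lithium (2R,3S,3aS,7aR)-5-methoxy-3-methyl-3a-(prop-2-en-1-yl)-2-(3,4,5-trimethoxyphenyl)-2,3,3a,7a-tetrahydro-1-benzofuran-6-olate | C=CC[C@]12C=C(OC)C(O[Li])=C[C@H]1O[C@@H](c1cc(OC)c(OC)c(OC)c1)[C@H]2C | intermediate (not isolated)
21 | (2R,3S,3aS)-5-methoxy-3-methyl-3a-(prop-2-en-1-yl)-2-(3,4,5-trimethoxyphenyl)-3,3a-dihydro-1-benzofuran-6(2H)-one | C=CC[C@]12C=C(OC)C(=O)C=C1O[C@@H](c1cc(OC)c(OC)c(OC)c1)[C@H]2C | target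

**Step count**

Total: 11 steps. Longest linear sequence: 9 steps (steps 3–11 from (2R)-butane-1,2,4-triol; the branch through steps 1, 2 and 5–11 is equally long).

**Steps most likely to fail**

Step 6 (key step). The benzylic C2–O1 bond of the product may ionise under the Lewis acid and scramble C2, the axial-methyl chair may lose out to less ordered pathways, and hydrogen chloride released from the free hydroxyl or unproductive opening of the six-membered acetal may degrade the allylic alcohol. The fallback changes the way the oxocarbenium ion is generated to the established substrate class, a 4-alkenyl-1,3-dioxolane without free hydroxyl groups. It sets out from 9 and returns at 14. Mild hydrolysis of the acetal of 9 (AcOH, H2O, THF) should give (3R,4S,5Z)-5-(prop-2-en-1-yl)hept-5-ene-1,3,4-triol F1. Selective silylation of the primary hydroxyl (t-BuPh2SiCl, imidazole, CH2Cl2) should give (3R,4S,5Z)-1-{[tert-butyl(diphenyl)silyl]oxy}-5-(prop-2-en-1-yl)hept-5-ene-3,4-diol F2. Acetalisation of the vicinal diol with aldehyde 5 (pyridinium p-toluenesulfonate, MgSO4, CH2Cl2) should give tert-butyl(2-{(4R,5S)-5-[(2Z)-hexa-2,5-dien-3-yl]-2-(3,4,5-trimethoxyphenyl)-1,3-dioxolan-4-yl}ethoxy)diphenylsilane F3. Its Prins cyclisation–pinacol rearrangement (SnCl4, CH2Cl2, −78 °C) should give (2R,3R,4S,5R)-2-(2-{[tert-butyl(diphenyl)silyl]oxy}ethyl)-4-methyl-3-(prop-2-en-1-yl)-5-(3,4,5-trimethoxyphenyl)oxolane-3-carbaldehyde F4, which cannot form a lactol and can be quenched cold. Reduction (NaBH4, MeOH) should give [(2R,3S,4S,5R)-2-(2-{[tert-butyl(diphenyl)silyl]oxy}ethyl)-4-methyl-3-(prop-2-en-1-yl)-5-(3,4,5-trimethoxyphenyl)oxolan-3-yl]methanol F5, and desilylation (n-Bu4NF, THF; aq NH4Cl) should give diol 14.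

Step 5. Chelation of lithium between the aldehyde and the ring oxygen may compete with the Felkin–Anh pathway and give poor facial selectivity at the new carbinol centre. The fallback sets this centre by reduction instead of addition. It sets out from 9 (as its mixture with the 1R epimer) and returns at 9. Oxidation of the mixture (Dess–Martin periodinane, NaHCO3, CH2Cl2) should give (2Z)-2-(prop-2-en-1-yl)-1-[(2R,4R)-2-(3,4,5-trimethoxyphenyl)-1,3-dioxan-4-yl]but-2-en-1-one F6. Chelation-controlled 1,2-reduction with Zn(BH4)2 (Et2O, −30 °C), in which zinc bridges the ketone and the adjacent ring oxygen and hydride is delivered from the face of the small α-hydrogen, should give the anti alcohol 9.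

Step 11. The lithium enolate at C7 may expel the ring oxygen at C7a (β-elimination that opens the oxolane), or the syn-elimination toward the oxygen-bearing C7a may be slow. The fallback uses soft enolisation and a palladium-mediated dehydrogenation (Saegusa–Ito oxidation). It sets out from 19 and returns at 21. Silylation (Me3SiOSO2CF3, Et3N, CH2Cl2, 0 °C) should give {[(2R,3S,3aS,7aR)-5-methoxy-3-methyl-3a-(prop-2-en-1-yl)-2-(3,4,5-trimethoxyphenyl)-2,3,3a,7a-tetrahydro-1-benzofuran-6-yl]oxy}(trimethyl)silane F7, and treatment with Pd(OAc)2 (1.1 equiv, MeCN, rt) should give 21 by β-hydride elimination from the palladium enolate.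

**Further compounds**

F1 | step 6 | (3R,4S,5Z)-5-(prop-2-en-1-yl)hept-5-ene-1,3,4-triol | C=CC/C(=C/C)[C@H](O)[C@H](O)CCO
F2 | step 6 | (3R,4S,5Z)-1-{[tert-butyl(diphenyl)silyl]oxy}-5-(prop-2-en-1-yl)hept-5-ene-3,4-diol | C=CC/C(=C/C)[C@H](O)[C@H](O)CCO[Si](c1ccccc1)(c1ccccc1)C(C)(C)C
F3 | step 6 | tert-butyl(2-{(4R,5S)-5-[(2Z)-hexa-2,5-dien-3-yl]-2-(3,4,5-trimethoxyphenyl)-1,3-dioxolan-4-yl}ethoxy)diphenylsilane (both acetal epimers) | C=CC/C(=C/C)[C@@H]1OC(c2cc(OC)c(OC)c(OC)c2)O[C@@H]1CCO[Si](c1ccccc1)(c1ccccc1)C(C)(C)C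
F4 | step 6 | (2R,3R,4S,5R)-2-(2-{[tert-butyl(diphenyl)silyl]oxy}ethyl)-4-methyl-3-(prop-2-en-1-yl)-5-(3,4,5-trimethoxyphenyl)oxolane-3-carbaldehyde | C=CC[C@]1(C=O)[C@@H](CCO[Si](c2ccccc2)(c2ccccc2)C(C)(C)C)O[C@@H](c2cc(OC)c(OC)c(OC)c2)[C@H]1C
F5 | step 6 | [(2R,3S,4S,5R)-2-(2-{[tert-butyl(diphenyl)silyl]oxy}ethyl)-4-methyl-3-(prop-2-en-1-yl)-5-(3,4,5-trimethoxyphenyl)oxolan-3-yl]methanol | C=CC[C@]1(CO)[C@@H](CCO[Si](c2ccccc2)(c2ccccc2)C(C)(C)C)O[C@@H](c2cc(OC)c(OC)c(OC)c2)[C@H]1C
F6 | step 5 | (2Z)-2-(prop-2-en-1-yl)-1-[(2R,4R)-2-(3,4,5-trimethoxyphenyl)-1,3-dioxan-4-yl]but-2-en-1-one | C=CC/C(=C/C)C(=O)[C@H]1CCO[C@@H](c2cc(OC)c(OC)c(OC)c2)O1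
F7 | step 11 | {[(2R,3S,3aS,7aR)-5-methoxy-3-methyl-3a-(prop-2-en-1-yl)-2-(3,4,5-trimethoxyphenyl)-2,3,3a,7a-tetrahydro-1-benzofuran-6-yl]oxy}(trimethyl)silane | C=CC[C@]12C=C(OC)C(O[Si](C)(C)C)=C[C@H]1O[C@@H](c1cc(OC)c(OC)c(OC)c1)[C@H]2C
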